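**Retrosynthetic overview**
- Last step, one flask: the target is split into a nucleophilic monomer, the (1E,3S,5S)-1,7-diarylhept-1-ene-3,5-diol, and an electrophilic monomer, a cis-(2R,3S) 4-acetoxystyryl epoxide. The C-3–C-3′ bond and the O-1–C-2 bond form in one cation cascade.
- Diol monomer ⇐ 1,3-syn reduction of a (5S)-ketol ⇐ Ipc2BCl aldol of cue-lure with 4-acetoxycinnamaldehyde.
- Epoxide monomer ⇐ cross-metathesis of a cis-vinyl epoxide with 4-acetoxystyrene ⇐ asymmetric chloroallylboration of a 4-arylbutanal ⇐ redox-relay Heck reaction of silylated 4-iodophenol with but-3-en-1-ol.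
- Ring order: the oxirane (a stereochemical relay) is made first in step 6; the oxane is the only ring of the target that is built, and it is closed last in step 8. The four benzene rings are bought.

Assumption: the presumed biosynthesis is taken to be attack of the styrene β-carbon of the (3S,5S)-hept-1-ene-3,5-diol monomer on a 3,4-epoxide (allyl-cation equivalent) of a second diarylheptanoid, with O-5 capturing the p-quinone-methide-type cation that results. Compound numbers follow the forward steps.

**Step 1**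
Reactants: 1 4-formylphenyl acetate; 2 (triphenylphosphoranylidene)acetaldehyde
Product: 3 (E)-3-(4-acetoxyphenyl)prop-2-enal
Conditions: toluene, 80 °C
Reagents that add atoms: none
Why: Wittig olefination with a stabilised formyl ylide gives the (E)-enal and stops after one homologation because the product enal is less electrophilic than the aryl aldehyde.

**Step 2**
Reactants: 4 4-(4-acetoxyphenyl)butan-2-one (cue-lure); 3 (E)-3-(4-acetoxyphenyl)prop-2-enal
Product: 7 (5S,6E)-1,7-bis(4-acetoxyphenyl)-5-hydroxyhept-6-en-3-one, via boron enolate 5 (not isolated), via boron aldolate 6 (not isolated)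
Conditions: (+)-Ipc2BCl (from (−)-α-pinene), Et3N, Et2O, −78 → 0 °C; 3, −78 → −20 °C; H2O2, MeOH, pH 7 buffer, 0 °C
Reagents that add atoms: none
Why: Paterson boron aldol reaction, in which Ipc2BCl/Et3N enolises the methyl ketone on the methyl side and the isopinocampheyl ligands steer the enolate onto the Si face of the enal to set C-5 as S (typically about 80% ee; the minor antipode is purged as diastereomers after fragment union).

**Step 3**
Reactants: 7 (5S,6E)-1,7-bis(4-acetoxyphenyl)-5-hydroxyhept-6-en-3-one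
Product: 10 (1E,3S,5S)-1,7-bis(4-hydroxyphenyl)hept-1-ene-3,5-diol, via diethylboron chelate 8 (not isolated), via diol diacetate 9 (not isolated)
Conditions: Et2BOMe, THF/MeOH 4:1, −78 °C; NaBH4; MeOH co-evaporation; K2CO3, MeOH, 0 °C → rt
Reagents that add atoms: none
Why: Narasaka–Prasad reduction, in which Et2BOMe ties hydroxyl and ketone into a six-membered boron chelate and external hydride attacks axially to give the 1,3-syn diol (new centre S), after which carbonate methanolysis removes both aryl acetates in the same flask.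

**Step 4**
Reactants: 11 4-iodophenol
Product: 12 tert-butyl(4-iodophenoxy)dimethylsilane
Conditions: TBSCl, imidazole, DMF, rt
Reagents that add atoms: tert-butyldimethylsilyl chloride (TBSCl), CC(C)(C)[Si](C)(C)Cl
Why: Standard silylation of a phenol; the aryl silyl ether survives steps 5–7 and falls in the final methanolysis.

**Step 5**
Reactants: 12 tert-butyl(4-iodophenoxy)dimethylsilane; 13 but-3-en-1-ol
Product: 14 4-[4-(tert-butyldimethylsilyloxy)phenyl]butanal
Conditions: Pd(OAc)2 (3 mol %), Bu4NCl, NaHCO3, DMF, 50 °C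
Reagents that add atoms: none
Why: Redox-relay (chain-walking) Heck reaction under Jeffery conditions, in which the aryl group adds to the terminal alkene carbon after oxidative addition to zerovalent palladium and repeated β-hydride elimination/re-insertion walks the metal to the carbinol carbon, releasing the aldehyde.

**Step 6**
Reactants: 14 4-[4-(tert-butyldimethylsilyloxy)phenyl]butanal; 15 allyl chloride
Product: 18 (2R,3S)-2-ethenyl-3-{3-[4-(tert-butyldimethylsilyloxy)phenyl]propyl}oxirane (cis), via O-boryl chlorohydrin 16 (not isolated), via syn-chlorohydrin 17 (not isolated)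
Conditions: 15, (+)-Ipc2BOMe (from (−)-α-pinene), LiNCy2, Et2O/THF, −95 °C; BF3·OEt2; 14, −95 °C, 4 h; HOCH2CH2NH2, rt; crude, DBU, CH2Cl2, rt
Reagents that add atoms: none
Why: Oehlschlager chloroallylboration (Brown-type allylboration), in which the (Z)-γ-chloroallylborane made in the flask adds through a chair Zimmerman–Traxler transition state, the pinene-derived ligands direct attack to the Re face of the aldehyde to give the syn (3S,4S) chlorohydrin, and DBU closes it with inversion at the chlorine-bearing carbon to the cis (2R,3S) vinyl epoxide.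

**Step 7**
Reactants: 18 (2R,3S)-2-ethenyl-3-{3-[4-(tert-butyldimethylsilyloxy)phenyl]propyl}oxirane; 19 4-ethenylphenyl acetate (4-acetoxystyrene, 3 equiv)
Product: 20 4-{(E)-2-[(2R,3S)-3-{3-[4-(tert-butyldimethylsilyloxy)phenyl]propyl}oxiran-2-yl]ethenyl}phenyl acetate (cis-epoxide)
Conditions: second-generation Grubbs catalyst RuCl2(=CHPh)(H2IMes)(PCy3) (5 mol %), CH2Cl2, 40 °C; chromatography on Et3N-deactivated silica
Reagents that add atoms: none
Why: Olefin cross-metathesis between a slowly homodimerising vinyl epoxide and an excess of the styrene partner gives the conjugated (E)-styryl epoxide under thermodynamic control without touching either stereocentre.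

**Step 8**
Reactants: 10 (1E,3S,5S)-1,7-bis(4-hydroxyphenyl)hept-1-ene-3,5-diol; 20 4-{(E)-2-[(2R,3S)-3-{3-[4-(tert-butyldimethylsilyloxy)phenyl]propyl}oxiran-2-yl]ethenyl}phenyl acetate (1.2 equiv)
Product: 23 (2S,3S,4S,6S)-3-[(1E,3R,4S)-4-hydroxy-1,7-bis(4-hydroxyphenyl)hept-1-en-3-yl]-2-(4-hydroxyphenyl)-6-[2-(4-hydroxyphenyl)ethyl]oxan-4-ol (CNP0132332.1), via tetrakis-TMS ether 21 (not isolated), via silylated cascade product 22 (not isolated)
Conditions: N,O-bis(trimethylsilyl)acetamide (BSA, 6 equiv), CH2Cl2, 40 °C; evaporate volatiles; 20, CH2Cl2, TMSOTf (0.2 equiv), −78 → −30 °C; Et3N; K2CO3, MeOH, rt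
Reagents that add atoms: none
Why: Proposed new method: after BSA persilylation masks every hydroxyl so that only the electron-rich styrene can attack, TMSOTf silylates the epoxide oxygen of 20 and the β-carbon of the 4-silyloxystyrene in 21 opens it at the allylic carbon in an SN2-type step with inversion (sets C-3′ R and leaves C-4′ S; the acetoxy group keeps the styryl arm from supporting a free cation); the alkene is attacked through a chair with the arylethyl chain equatorial (sets ring C-3), and the 4-silyloxybenzyl cation so formed is captured by the O-5 silyl ether to close the oxane with the aryl group equatorial (sets C-2; reversible benzylic ionisation makes the 2,6-cis six-membered ring the thermodynamic sink over the five-membered alternative), the released trimethylsilyl cation ending on O-4′ and carrying the chain, before carbonate methanolysis strips all silyl and acetyl groups; the closest known reaction types are Lewis-acid SN2 opening of vinyl epoxides by π-nucleophiles with inversion, the epoxide–alkene formal [3+2] annulation, and the acid-induced 6-endo oxa-cyclisation of 5-hydroxy styrenes through p-quinone-methide-like cations.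

**Compound list**
1 | 4-formylphenyl acetate (4-acetoxybenzaldehyde) | CC(=O)Oc1ccc(C=O)cc1 | starting material
2 | (triphenylphosphoranylidene)acetaldehyde | O=CC=P(c1ccccc1)(c1ccccc1)c1ccccc1 | starting material
3 | (E)-3-(4-acetoxyphenyl)prop-2-enal | CC(=O)Oc1ccc(/C=C/C=O)cc1 | intermediate
4 | 4-(4-acetoxyphenyl)butan-2-one (cue-lure) | CC(=O)CCc1ccc(OC(C)=O)cc1 | starting material
5 | diisopinocampheylboron enolate of 4 (O-boryl enol at the methyl terminus) | C=C(CCc1ccc(OC(C)=O)cc1)OB([C@H]2C[C@H]3C[C@@H]([C@@H]2C)C3(C)C)[C@H]2C[C@H]3C[C@@H]([C@@H]2C)C3(C)C | intermediate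
6 | O-diisopinocampheylboryl ether of 7 (boron aldolate, 5S) | CC(=O)Oc1ccc(/C=C/[C@@H](OB([C@H]2C[C@H]3C[C@@H]([C@@H]2C)C3(C)C)[C@H]2C[C@H]3C[C@@H]([C@@H]2C)C3(C)C)CC(=O)CCc2ccc(OC(C)=O)cc2)cc1 | intermediate
7 | (5S,6E)-1,7-bis(4-acetoxyphenyl)-5-hydroxyhept-6-en-3-one | CC(=O)Oc1ccc(/C=C/[C@@H](O)CC(=O)CCc2ccc(OC(C)=O)cc2)cc1 | intermediate
8 | O-diethylboryl chelate of 7 (boron on the 5-oxygen, coordinated by the ketone) | CCB(CC)O[C@H](/C=C/c1ccc(OC(C)=O)cc1)CC(=O)CCc1ccc(OC(C)=O)cc1 | intermediate
9 | (1E,3S,5S)-1,7-bis(4-acetoxyphenyl)hept-1-ene-3,5-diol (syn diol) | CC(=O)Oc1ccc(/C=C/[C@@H](O)C[C@@H](O)CCc2ccc(OC(C)=O)cc2)cc1 | intermediate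
10 | (1E,3S,5S)-1,7-bis(4-hydroxyphenyl)hept-1-ene-3,5-diol (syn diol) | Oc1ccc(/C=C/[C@@H](O)C[C@@H](O)CCc2ccc(O)cc2)cc1 | intermediate
11 | 4-iodophenol | Oc1ccc(I)cc1 | starting material
12 | tert-butyl(4-iodophenoxy)dimethylsilane | CC(C)(C)[Si](C)(C)Oc1ccc(I)cc1 | intermediate
13 | but-3-en-1-ol | C=CCCO | starting material
14 | 4-[4-(tert-butyldimethylsilyloxy)phenyl]butanal | CC(C)(C)[Si](C)(C)Oc1ccc(CCCC=O)cc1 | intermediate
15 | allyl chloride (3-chloroprop-1-ene) | C=CCCl | starting material
16 | O-diisopinocampheylboryl ether of 17 | C=C[C@H](Cl)[C@H](CCCc1ccc(O[Si](C)(C)C(C)(C)C)cc1)OB([C@H]2C[C@H]3C[C@@H]([C@@H]2C)C3(C)C)[C@H]2C[C@H]3C[C@@H]([C@@H]2C)C3(C)C | intermediate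
17 | (3S,4S)-7-[4-(tert-butyldimethylsilyloxy)phenyl]-3-chlorohept-1-en-4-ol (syn) | C=C[C@H](Cl)[C@@H](O)CCCc1ccc(O[Si](C)(C)C(C)(C)C)cc1 | intermediate
18 | (2R,3S)-2-ethenyl-3-{3-[4-(tert-butyldimethylsilyloxy)phenyl]propyl}oxirane (cis) | C=C[C@H]1O[C@H]1CCCc2ccc(O[Si](C)(C)C(C)(C)C)cc2 | intermediate
19 | 4-ethenylphenyl acetate (4-acetoxystyrene) | C=Cc1ccc(OC(C)=O)cc1 | starting material
20 | 4-{(E)-2-[(2R,3S)-3-{3-[4-(tert-butyldimethylsilyloxy)phenyl]propyl}oxiran-2-yl]ethenyl}phenyl acetate (cis-epoxide) | CC(=O)Oc1ccc(/C=C/[C@H]2O[C@H]2CCCc3ccc(O[Si](C)(C)C(C)(C)C)cc3)cc1 | intermediate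
21 | tetrakis(trimethylsilyl) ether of 10 (both phenols and both alcohols silylated) | C[Si](C)(C)Oc1ccc(/C=C/[C@@H](O[Si](C)(C)C)C[C@@H](O[Si](C)(C)C)CCc2ccc(O[Si](C)(C)C)cc2)cc1 | intermediate
22 | 23 with every centre configured as in 23, carrying TMS on O-4, on O-4′ and on the phenols of the 2-aryl and 6-arylethyl groups, acetyl on the styryl phenol and TBS on the arylpropyl phenol | CC(=O)Oc1ccc(/C=C/[C@H]([C@@H]2[C@@H](c3ccc(O[Si](C)(C)C)cc3)O[C@@H](CCc3ccc(O[Si](C)(C)C)cc3)C[C@@H]2O[Si](C)(C)C)[C@@H](O[Si](C)(C)C)CCCc2ccc(O[Si](C)(C)C(C)(C)C)cc2)cc1 | intermediate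
23 | (2S,3S,4S,6S)-3-[(1E,3R,4S)-4-hydroxy-1,7-bis(4-hydroxyphenyl)hept-1-en-3-yl]-2-(4-hydroxyphenyl)-6-[2-(4-hydroxyphenyl)ethyl]oxan-4-ol | Oc1ccc(/C=C/[C@H]([C@@H]2[C@@H](c3ccc(O)cc3)O[C@@H](CCc3ccc(O)cc3)C[C@@H]2O)[C@@H](O)CCCc2ccc(O)cc2)cc1 | target

**Totals**
Total step count: 8. Longest linear sequence: 5 steps (steps 4, 5, 6, 7, 8, from 4-iodophenol); the other branch is steps 1, 2, 3, 8.

**The three steps most likely to fail, each with a fallback**

Step 8 is the main risk. The cation may be captured kinetically by the epoxide-derived oxygen to give a five-membered ring, the styryl epoxide may open with partial loss of stereospecificity or at the benzylic terminus, and 21 may self-ionise at its allylic silyl ether. The fallback replaces the one-pot cascade by a two-stage ring expansion and sets out from 10 and 20. The union is run on 21 with stoichiometric BF3·OEt2 at −78 °C, so that the boron-bound alkoxide closes the cation to the all-trans 2-aryl oxolane, the silylated tetrahydrofuran isomer F1. Methanolysis (K2CO3, MeOH) gives the free tetrahydrofuran hexaol F2. Because F2 carries a free 4-hydroxyphenyl group on the ring carbon next to oxygen, catalytic camphorsulfonic acid in HFIP/CH2Cl2 at 0 °C opens it reversibly to the p-quinone methide, which recloses through O-5 in a chair to the oxane. The route is rejoined at 23.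

Step 6 is the second risk. The α-chloroallyl anion and its borane decompose above −95 °C, and the crude chlorohydrin must survive the boron work-up. The fallback uses alkoxyallylboration and closes the epoxide from the other oxygen; it sets out from 14. Brown (Z)-γ-(methoxymethoxy)allylboration with the antipodal (−)-Ipc2BOMe (allyl methoxymethyl ether, sBuLi, BF3·OEt2, −78 °C) attacks the Si face and gives (3R,4R)-7-[4-(tert-butyldimethylsilyloxy)phenyl]-3-(methoxymethoxy)hept-1-en-4-ol F3. MsCl/Et3N converts it into the mesylate F4, Me2BBr at −78 °C removes the methoxymethyl group to give the hydroxy mesylate F5, and NaH in THF closes the oxirane with inversion at C-4. The route is rejoined at 18.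

Step 7 is the third risk. Cross-metathesis of the hindered vinyl epoxide may be slow, and 20 is acid-labile on purification. The fallback installs the styryl arm after the ring is made and sets out from 18 and 10. The union of step 8 is run with 18 in place of 20, a clean SN2 opening of a non-benzylic vinyl epoxide, to give the silylated vinyl oxane F6. Methanolysis gives the vinyl pentaol F7. Cross-metathesis of F7 with 19 under the step 7 catalyst, now with no epoxide present, gives the styryl mono-acetate F8, and K2CO3/MeOH cleaves the acetate. The route is rejoined at 23.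

**Further compounds**
F1 | step 8 | silylated tetrahydrofuran isomer: all-trans oxolane formed by closure through the epoxide oxygen, with four TMS, one TBS and one acetyl group as in 22 | CC(=O)Oc1ccc(/C=C/[C@H]2[C@H](CCCc3ccc(O[Si](C)(C)C(C)(C)C)cc3)O[C@@H](c3ccc(O[Si](C)(C)C)cc3)[C@@H]2[C@@H](O[Si](C)(C)C)C[C@@H](O[Si](C)(C)C)CCc2ccc(O[Si](C)(C)C)cc2)cc1
F2 | step 8 | tetrahydrofuran hexaol: 2-(4-hydroxyphenyl)-3-[(1S,3S)-1,3-dihydroxy-5-(4-hydroxyphenyl)pentyl]-4-[(E)-2-(4-hydroxyphenyl)ethenyl]-5-[3-(4-hydroxyphenyl)propyl]oxolane, ring substituents 2,3-trans, 3,4-trans, 4,5-trans | Oc1ccc(/C=C/[C@H]2[C@H](CCCc3ccc(O)cc3)O[C@@H](c3ccc(O)cc3)[C@@H]2[C@@H](O)C[C@@H](O)CCc2ccc(O)cc2)cc1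
F3 | step 6 | (3R,4R)-7-[4-(tert-butyldimethylsilyloxy)phenyl]-3-(methoxymethoxy)hept-1-en-4-ol | C=C[C@@H](OCOC)[C@H](O)CCCc1ccc(O[Si](C)(C)C(C)(C)C)cc1
F4 | step 6 | (3R,4R)-7-[4-(tert-butyldimethylsilyloxy)phenyl]-3-(methoxymethoxy)hept-1-en-4-yl methanesulfonate | C=C[C@@H](OCOC)[C@H](OS(C)(=O)=O)CCCc1ccc(O[Si](C)(C)C(C)(C)C)cc1
F5 | step 6 | (3R,4R)-7-[4-(tert-butyldimethylsilyloxy)phenyl]-3-hydroxyhept-1-en-4-yl methanesulfonate | C=C[C@@H](O)[C@H](OS(C)(=O)=O)CCCc1ccc(O[Si](C)(C)C(C)(C)C)cc1
F6 | step 7 | silylated vinyl oxane: 22 with an ethenyl group in place of the 4-acetoxystyryl group, same configuration | C=C[C@H]([C@@H]1[C@@H](c2ccc(O[Si](C)(C)C)cc2)O[C@@H](CCc2ccc(O[Si](C)(C)C)cc2)C[C@@H]1O[Si](C)(C)C)[C@@H](O[Si](C)(C)C)CCCc1ccc(O[Si](C)(C)C(C)(C)C)cc1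
F7 | step 7 | (2S,3S,4S,6S)-3-[(3R,4S)-4-hydroxy-7-(4-hydroxyphenyl)hept-1-en-3-yl]-2-(4-hydroxyphenyl)-6-[2-(4-hydroxyphenyl)ethyl]oxan-4-ol | C=C[C@H]([C@@H]1[C@@H](c2ccc(O)cc2)O[C@@H](CCc2ccc(O)cc2)C[C@@H]1O)[C@@H](O)CCCc1ccc(O)cc1
F8 | step 7 | 23 acetylated on the styryl phenol only (4-acetoxystyryl), same configuration | CC(=O)Oc1ccc(/C=C/[C@H]([C@@H]2[C@@H](c3ccc(O)cc3)O[C@@H](CCc3ccc(O)cc3)C[C@@H]2O)[C@@H](O)CCCc2ccc(O)cc2)cc1
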